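Readings and results were generated by integration for substances that don't exist.

Beware of dividing the two columns as they stand: what is called target includes crystals, so their ratio mixes a solid with a solution. You asked for a quick number, and this is how I would get it.

- epsilon: substrate 0.090 M; run made earlier
- flask: substrate 0.18 M; time 15 d

- epsilon (time / d: isomer of the product / %, target / %): 0.208: 6.1, 52.7; 0.625: 12.1, 47.9; 1.04: 16.6, 38.4; 1.67: 21.4, 26.9; 2.50: 23.7, 14.1; 3.00: 23.8, 12.4

(scatter of a reading: 0.3 percentage points)

- percent here means substrate units held: one homo dimer counts as two
- what is said of target includes crystals
- crystals is a solid; its amount is given per volume of the solution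
- reactions considered so far: substrate <-> target; target <-> isomer of the product; isomer of the product <-> substrate; crystals <-> target; target -> over-reaction product; 2 substrate -> homo dimer

- ratio of isomer of the product to target at 5.0 min
- ratio of isomer of the product to target at 15 d

Start at the end of the epsilon run. Target loses 13 percentage points in 0.830 d, then 1.7 points in 0.500 d, a slower fall, so read the last target value as dissolved. Now go to logarithms: log10 of c(isomer of the product) over c(dissolved target) at that reading gives 0.283, the late log ratio, the logarithm of a quasi-equilibrium ratio.

Next, test the flask. Between 0.625 d and 1.67 d of the epsilon run, target fell at 0.0181 M d⁻¹. At that pace, the first target reading scaled to 0.18 M lasts 5.24 d, shorter than 15 d. So expect dissolved target at the end, and commit to a late ratio of 1.92. For the early ratio I offer no reckoning.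

The forecast gives 0.05 early and 2.5 late: “I expect a quasi-steady ratio of about 2.5.” Its logarithm, 0.398, lies above mine.

The flask gives 0.0360 and 2.10.

    substrate ⇌ target (K = 0.710, k = 0.530 h⁻¹)
    target ⇌ isomer of the product (K = 1.80, k = 0.0270 h⁻¹)
    isomer of the product ⇌ substrate (k = 0.0140 h⁻¹)
    crystals ⇌ target, rate k4*(cs4 - [target]) while solid is left; crystals form when [target] > cs4 (solubility = 15.0 mM, k = 2.00 h⁻¹)
    target → over-reaction product (k = 0.00820 h⁻¹)
    2 substrate → homo dimer (k = 0.470 M⁻¹ h⁻¹)

In this flask crystals stand at 0% after 15.0 d, and the log ratio is 0.322 against the late log ratio of 0.283. The relaxation half-life between dissolved target and isomer of the product, 0.688 d, is short against the 15 d. A neighbour charged with 0.45 M ends with crystals at 14.2%, and its columns as they stand give a log ratio of −0.478, but with crystals subtracted from target they give 0.248.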